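**Retrosynthetic overview**

1. Locants follow the phthalides. Unit A is the (Z)-butylidene butenolide (C-1, O-2, C-3, C-8) on ring A (C-3a, C-4, C-5, C-6, C-7, C-7a). Unit B (primed) is the (E)-butylidene lactone and ring B on C-3a'/C-7a'. The cyclobutane is C-6, C-7, C-3a', C-7a'.
2. Endgame: C-6'=C-7' by dehydration of a C-7' alcohol; lactone B by anti iodolactonisation of a C-3a' ethynyl / C-7a' carboxylic acid pair and Negishi propylation (E); butenolide A by cyclodehydration of a ring A γ-keto acid (Z).
3. Key disconnection: ring A by Diels–Alder reaction of the exocyclic diene C-5=C-6–C-7=C-7a (ester on C-7a) with hept-1-yn-3-one (C-4≡C-3a), forming C-4–C-5 and C-3a–C-7a. Enabling feature: C-6 and C-7 are adjacent cyclobutane carbons that each carry one exocyclic ring A carbon, so the four-membered ring locks the diene s-cis, and the C-3a=C-7a alkene of ring A bears an acyl and a carboxyl carbon. Directed hydrogenation of the resulting C-6=C-7 bond then sets both CH centres.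
4. Cyclobutane by [2+2] photocycloaddition of allene to a bicyclic butenolide (ring B plus the C-1'/C-3' lactone), anti to a C-7' silyloxy group that comes from a CBS reduction, the only source of absolute configuration.
5. Ring order: ring B (from an arene) → C-1'/C-3' butenolide → cyclobutane → ring A → butenolide A → lactone B → ring B alkene.

Key step: step 12

Assumption: the large/small model of the CBS reduction (alkenyl carbon as the large group) is taken to hold for 5, so the (R)-catalyst gives the (7S)-alcohol; otherwise the (S)-catalyst is used.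

**Route**

Step 1
Reactants: 1 3-methoxybenzyl alcohol
Product: 3 enone alcohol 3-(hydroxymethyl)cyclohex-2-en-1-one, via dihydroanisole enol ether 2 (not isolated)
Conditions: Li, NH3 (l), tBuOH, THF, −78 → −33 °C; then aq. HCl, THF, 23 °C
Reagents that add atoms: water O
Why: Birch reduction of the anisole ring (the benzylic alkoxide resists hydrogenolysis) gives the 1,4-dihydro enol ether, which acid hydrolyses and isomerises to the conjugated enone that becomes ring B.

Step 2
Reactants: 3 enone alcohol
Product: 4 bromo enone 2-bromo-3-(hydroxymethyl)cyclohex-2-en-1-one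
Conditions: Br2, CH2Cl2, 0 °C; then Et3N, 0 → 23 °C
Reagents that add atoms: bromine BrBr
Why: Bromine addition to the enone alkene and E1cB loss of HBr with Et3N is the standard α-bromination of cycloalkenones, the only removable hydrogen being the one α to the ketone.

Step 3
Reactants: 4 bromo enone
Product: 5 keto butenolide 5,6-dihydro-2-benzofuran-1,7(3H,4H)-dione
Conditions: CO (1 atm), Pd(PPh3)4 (5 mol %), Et3N, MeCN, 70 °C
Reagents that add atoms: carbon monoxide [C-]#[O+]
Why: Palladium-catalysed carbonylative lactonisation (oxidative addition into the vinyl bromide, CO insertion, capture of the acylpalladium by the cis hydroxymethyl group) closes the butenolide whose C=O is the future C-1' and whose CH2O is the future C-3'.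

Step 4
Reactants: 5 keto butenolide
Product: 6 allylic alcohol (7S)-7-hydroxy-4,5,6,7-tetrahydro-2-benzofuran-1(3H)-one
Conditions: (R)-2-methyl-CBS-oxazaborolidine (20 mol %), catecholborane, toluene, −78 → −40 °C
Reagents that add atoms: none
Why: Corey–Bakshi–Shibata reduction of the cyclic enone, with the alkenyl carbon as the large group, should give the (7S)-allylic alcohol by 1,2-hydride delivery; this is the only source of absolute configuration.

Step 5
Reactants: 6 allylic alcohol
Product: 7 silyl ether (7S)-7-[(tert-butyldimethylsilyl)oxy]-4,5,6,7-tetrahydro-2-benzofuran-1(3H)-one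
Conditions: TBSCl, imidazole, DMF, 23 °C
Reagents that add atoms: tert-butyldimethylsilyl chloride CC(C)(C)[Si](C)(C)Cl
Why: Standard silylation of the secondary alcohol; the bulky silyl ether is the facial control element for step 6 and masks the later ring B alkene.

Step 6
Reactants: 7 silyl ether; 8 allene (excess)
Product: 9 propellane lactone with an exocyclic methylene on C-6 and a CH2 at C-7
Conditions: hν (300 nm, Pyrex), acetone, −40 °C
Reagents that add atoms: none
Why: Acetone-sensitised [2+2] photocycloaddition of the α,β-unsaturated lactone to allene should take place on the face opposite the allylic silyloxy group and head to head (central allene carbon to the lactone α-carbon C-7a'), so that the cis-fused propellane with both quaternary centres C-3a' and C-7a' is formed.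

Step 7
Reactants: 9 propellane lactone
Product: 10 allylic alcohol with OH at C-7
Conditions: SeO2 (cat.), tBuOOH, CH2Cl2, 23 °C
Reagents that add atoms: tert-butyl hydroperoxide CC(C)(C)OO
Why: Selenium dioxide allylic oxidation (ene reaction then [2,3]-shift) can only attack C-7, the single allylic CH2, and returns the exocyclic double bond to C-6.

Step 8
Reactants: 10 allylic alcohol
Product: 11 exocyclic enone (C-7 ketone next to the C-6 methylene)
Conditions: Dess–Martin periodinane, CH2Cl2, 0 → 23 °C
Reagents that add atoms: none
Why: Dess–Martin oxidation of the allylic alcohol gives the exocyclic enone without touching lactone or silyl ether.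

Step 9
Reactants: 11 exocyclic enone; 12 tert-butyl 2-(trimethylsilyl)acetate
Product: 14 diene ester with the tert-butyl ester on the C-7=C-7a alkene, via β-hydroxysilane adduct 13 (not isolated)
Conditions: 12, LiN(iPr)2, THF, −78 °C; CeCl3; then 11, −78 → 23 °C
Reagents that add atoms: none
Why: Peterson olefination: the cerium-modified lithium enolate of the α-silyl ester adds 1,2 to the strained cyclobutanone and the β-silyl alkoxide eliminates to the cross-conjugated dienoate, whose two exocyclic alkenes are held s-cis by the four-membered ring (both enoate geometries are carried on).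

Step 10
Reactants: 14 diene ester
Product: 16 pseudo-acid diene (hydroxylactone C-3'H(OH)–O–C-1'(=O)), via hydroxy acid lithium salt 15 (not isolated)
Conditions: LiOH, THF/H2O, 23 °C; evaporate; 2-iodoxybenzoic acid, DMSO, 23 °C; aq. HCl work-up
Reagents that add atoms: lithium hydroxide [Li+].[OH-]
Why: Saponification opens the lactone to the carboxylate (C-1') and primary alcohol (C-3'), oxidation of the alcohol with 2-iodoxybenzoic acid gives the aldehyde, and acidification closes it to the hydroxylactone, a masked aldehyde acid whose OH will direct step 13.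

Step 11
Reactants: 17 hept-1-yn-3-ol
Product: 18 hept-1-yn-3-one
Conditions: MnO2, CH2Cl2, 23 °C
Reagents that add atoms: none
Why: MnO2 oxidation of the propargylic alcohol gives the ynone dienophile.

Step 12
Reactants: 16 pseudo-acid diene; 18 hept-1-yn-3-one
Product: 19 Diels–Alder adduct with ring A as a cyclohexa-1,4-diene
Conditions: 18 (excess), BHT (cat.), toluene, 110 °C, sealed tube
Reagents that add atoms: none
Why: Mechanism: thermal, concerted but asynchronous [4+2] cycloaddition (Diels–Alder reaction) between the exocyclic diene C-5=C-6–C-7=C-7a of 16 and the ynone C-4≡C-3a of 18. The closest known reaction types are Diels–Alder reactions of 1,2-bis(alkylidene)cyclobutanes and of 1-alkoxycarbonyl-1,3-dienes with acetylenic ketones. Ring A is closed in suprafacial [4+2] mode, C-4–C-5 and C-3a–C-7a forming together and leaving the C-6=C-7 and C-3a=C-4 double bonds of a cyclohexa-1,4-diene. The only new stereocentre, C-7a, is not controlled and is erased in step 14, so both enoate geometries of 16 and both diene faces converge. The step needs regioselectivity (acyl carbon next to the ester-bearing carbon), which the ortho rule secures because the largest HOMO coefficient of the 1-acceptor-substituted diene lies on the remote terminus C-5 and pairs with the β-carbon C-4 of the ynone; it also needs an s-cis diene, which the four-membered ring enforces.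

Step 13
Reactants: 19 Diels–Alder adduct
Product: 20 dihydro adduct with cis hydrogens at C-6 and C-7
Conditions: H2 (1 atm), [Ir(cod)(PCy3)(py)]PF6 (10 mol %), CH2Cl2, 23 °C
Reagents that add atoms: none
Why: Hydroxyl-directed hydrogenation: the hemiacetal OH on C-3' and the lactone carbonyl bind the cationic iridium on the lactone face of the tetrasubstituted cyclobutene (ring B shields the other face), so both hydrogens add there and C-6 and C-7 become cis CH centres with ring A on the ring B face, while the electron-poor enone alkene is left.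

Step 14
Reactants: 20 dihydro adduct
Product: 22 alkynoic acid (ethynyl on C-3a', CO2H on C-7a'), via conjugated keto ester 21 (not isolated)
Conditions: dimethyl (1-diazo-2-oxopropyl)phosphonate, K2CO3, MeOH, 0 → 23 °C; acidic work-up
Reagents that add atoms: dimethyl (1-diazo-2-oxopropyl)phosphonate COP(=O)(OC)C(=[N+]=[N-])C(C)=O
Why: Under K2CO3 in methanol the skipped alkene moves into conjugation with ketone and ester (C-3a=C-7a, erasing C-7a and keeping the cis ring fusion) and the pseudo-acid opens to the aldehyde, which the Ohira–Bestmann reagent (Seyferth–Gilbert homologation) converts into the terminal alkyne on C-3a' next to the C-7a' carboxylic acid.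

Step 15
Reactants: 22 alkynoic acid
Product: 25 (Z)-butylidene butenolide alkynoic acid with free C-7' OH, via keto diacid 23 (not isolated), via hydroxybutenolide 24 (not isolated)
Conditions: CF3CO2H, H2O, CH2Cl2, 23 °C; then TsOH·H2O (cat.), toluene, 70 °C
Reagents that add atoms: none
Why: Acid removes the tert-butyl ester and the silyl ether, the cis γ-keto acid closes to the hydroxybutenolide and acid-catalysed dehydration gives the thermodynamically preferred (Z)-butylidene butenolide (propyl on the oxygen side, away from C-4).

Step 16
Reactants: 25 (Z)-butylidene butenolide alkynoic acid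
Product: 26 (E)-iodomethylene lactone
Conditions: I2, NaHCO3, MeCN/H2O, 0 °C, dark
Reagents that add atoms: iodine [I][I]
Why: Iodolactonisation of the 4-alkynoic acid is a 5-exo-dig anti addition of carboxylate and iodonium across the alkyne, which places iodine trans to the ring oxygen, i.e. the (E)-iodomethylene lactone.

Step 17
Reactants: 26 (E)-iodomethylene lactone; 27 n-propylzinc bromide
Product: 28 hydroxy precursor (7'-hydroxy-6',7'-dihydro target)
Conditions: 27 (excess), Pd(dppf)Cl2 (5 mol %), THF, 23 °C
Reagents that add atoms: none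
Why: Negishi coupling of the alkenyl iodide with the primary alkylzinc reagent proceeds with retention of alkene geometry (the dppf ligand suppresses β-hydride elimination), so propyl ends trans to the ring oxygen, the (E)-butylidene lactone.

Step 18
Reactants: 28 hydroxy precursor
Product: 29 target CNP0371639.1
Conditions: Burgess reagent (methyl N-(triethylammoniosulfonyl)carbamate), toluene, 70 °C
Reagents that add atoms: none
Why: Burgess dehydration (syn elimination of the sulfamate ester) can only give the C-6'=C-7' alkene because C-7a' is quaternary, which removes the auxiliary stereocentre and should give the target.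

**Compound list**

1 | 3-methoxybenzyl alcohol | COc1cccc(CO)c1 | starting material
2 | (5-methoxycyclohexa-1,4-dien-1-yl)methanol | COC1=CCC=C(CO)C1 | intermediate
3 | 3-(hydroxymethyl)cyclohex-2-en-1-one | O=C1C=C(CO)CCC1 | intermediate
4 | 2-bromo-3-(hydroxymethyl)cyclohex-2-en-1-one | O=C1C(Br)=C(CO)CCC1 | intermediate
5 | 5,6-dihydro-2-benzofuran-1,7(3H,4H)-dione | O=C1OCC2=C1C(=O)CCC2 | intermediate
6 | (7S)-7-hydroxy-4,5,6,7-tetrahydro-2-benzofuran-1(3H)-one | O=C1OCC2=C1[C@@H](O)CCC2 | intermediate
7 | (7S)-7-[(tert-butyldimethylsilyl)oxy]-4,5,6,7-tetrahydro-2-benzofuran-1(3H)-one | O=C1OCC2=C1[C@@H](O[Si](C)(C)C(C)(C)C)CCC2 | intermediate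
8 | propa-1,2-diene (allene) | C=C=C | starting material
9 | propellane lactone: cyclobutane across C-3a'/C-7a' of 7 on the face anti to OTBS, =CH2 on C-6 (bonded to C-7a'), CH2 at C-7 | C=C1C[C@@]2(COC3=O)CCC[C@H](O[Si](C)(C)C(C)(C)C)[C@@]123 | intermediate
10 | allylic alcohol: 9 with OH at C-7 (both C-7 epimers) | C=C1C(O)[C@@]2(COC3=O)CCC[C@H](O[Si](C)(C)C(C)(C)C)[C@@]123 | intermediate
11 | exocyclic enone: C-7 ketone next to the C-6 methylene | C=C1C(=O)[C@@]2(COC3=O)CCC[C@H](O[Si](C)(C)C(C)(C)C)[C@@]123 | intermediate
12 | tert-butyl 2-(trimethylsilyl)acetate | CC(C)(C)OC(=O)C[Si](C)(C)C | starting material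
13 | β-hydroxysilane adduct at C-7 (metal alkoxide in the flask, diastereomer mixture) | C=C1C(O)(C([Si](C)(C)C)C(=O)OC(C)(C)C)[C@@]2(COC3=O)CCC[C@H](O[Si](C)(C)C(C)(C)C)[C@@]123 | intermediate
14 | diene ester: tert-butyl ester on the C-7=C-7a alkene (E/Z mixture, geometry left open), C-5H2=C-6, lactone C-1'(=O)–O–C-3'H2 | C=C1C(=CC(=O)OC(C)(C)C)[C@@]2(COC3=O)CCC[C@H](O[Si](C)(C)C(C)(C)C)[C@@]123 | intermediate
15 | hydroxy acid (lithium salt in the flask): CO2H on C-7a', CH2OH on C-3a' | C=C1C(=CC(=O)OC(C)(C)C)[C@@]2(CO)CCC[C@H](O[Si](C)(C)C(C)(C)C)[C@@]12C(=O)O | intermediate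
16 | pseudo-acid diene: hydroxylactone C-3'H(OH)–O–C-1'(=O) (both C-3' epimers) | C=C1C(=CC(=O)OC(C)(C)C)[C@@]2(C(O)OC3=O)CCC[C@H](O[Si](C)(C)C(C)(C)C)[C@@]123 | intermediate
17 | hept-1-yn-3-ol (racemic) | C#CC(O)CCCC | starting material
18 | hept-1-yn-3-one | C#CC(=O)CCCC | intermediate
19 | Diels–Alder adduct: ring A cyclohexa-1,4-diene (C-6=C-7, C-3a=C-4), CO2tBu on C-7a (both epimers), pentanoyl on C-3a | CC(C)(C)OC(=O)C1C(C(=O)CCCC)=CCC2=C1[C@@]1(C(O)OC3=O)CCC[C@H](O[Si](C)(C)C(C)(C)C)[C@@]213 | intermediate
20 | dihydro adduct: cis H at C-6 and C-7 (ring A on the ring B face), C-3a=C-4 kept | CC(C)(C)OC(=O)C1C(C(=O)CCCC)=CC[C@H]2[C@@H]1[C@@]1(C(O)OC3=O)CCC[C@H](O[Si](C)(C)C(C)(C)C)[C@@]213 | intermediate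
21 | conjugated keto ester: C-3a=C-7a, C-4H2 (pseudo-acid, open as aldehyde carboxylate in the flask) | CC(C)(C)OC(=O)C1=C(C(=O)CCCC)CC[C@H]2[C@@H]1[C@@]1(C(O)OC3=O)CCC[C@H](O[Si](C)(C)C(C)(C)C)[C@@]213 | intermediate
22 | alkynoic acid: ethynyl on C-3a', CO2H on C-7a', ring A keto tert-butyl ester, OTBS at C-7' | CC(C)(C)OC(=O)C1=C(C(=O)CCCC)CC[C@H]2[C@@H]1[C@@]1(C#C)CCC[C@H](O[Si](C)(C)C(C)(C)C)[C@@]21C(=O)O | intermediate
23 | keto diacid with free C-7' OH | OC(=O)C1=C(C(=O)CCCC)CC[C@H]2[C@@H]1[C@@]1(C#C)CCC[C@H](O)[C@@]21C(=O)O | intermediate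
24 | hydroxybutenolide (C-3 hemiketal, both epimers) | CCCCC1(O)OC(=O)C2=C1CC[C@H]1[C@@H]2[C@@]2(C#C)CCC[C@H](O)[C@@]12C(=O)O | intermediate
25 | (Z)-butylidene butenolide alkynoic acid with C-7' OH | CCC/C=C1\OC(=O)C2=C1CC[C@H]1[C@@H]2[C@@]2(C#C)CCC[C@H](O)[C@@]12C(=O)O | intermediate
26 | (E)-iodomethylene lactone | CCC/C=C1\OC(=O)C2=C1CC[C@H]1[C@@H]2[C@@]23CCC[C@H](O)[C@@]12C(=O)O/C3=C/I | intermediate
27 | n-propylzinc bromide (solution in THF) | CCC[Zn]Br | starting material
28 | hydroxy precursor: target with C-6'H2 and C-7'H(OH) in place of the ring B alkene | CCC/C=C1\OC(=O)C2=C1CC[C@H]1[C@@H]2[C@@]23CCC[C@H](O)[C@@]12C(=O)O/C3=C/CCC | intermediate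
29 | CNP0371639.1 | CCC/C=C1\OC(=O)C2=C1CC[C@H]1[C@@H]2[C@@]23CCC=C[C@@]12C(=O)O/C3=C/CCC | target

**Step count and risks**

Total step count: 18. Longest linear sequence: 17 steps (steps 1–10 and 12–18; step 11 is a one-step side branch).

The three steps most likely to fail:

Step 12 (key Diels–Alder reaction). The electron-poor diene may add so slowly that the ynone polymerises, or the orientation of the addition may erode. Fallback, setting out from 16: an α-bromo enone is used as a more reactive ynone equivalent. Commercial hept-1-en-3-one is brominated to 1,2-dibromoheptan-3-one F1 and dehydrobrominated with Et3N to 2-bromohept-1-en-3-one F2. Its Diels–Alder reaction with 16 should give the bromo ketone adduct F3, and loss of HBr (Et3N) the linearly conjugated dienone F4. Directed hydrogenation of F4 under the conditions of step 13 comes back to the route at 21, which enters the homologation of step 14.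

Step 13 (directed hydrogenation). Hydrogen may be delivered from the ring B face, or the enone alkene may be reduced as well. Fallback, setting out from 19: Et3N isomerises the skipped diene to the conjugated dienone F5 (same constitution as F4). This is reduced in the 1,6 sense with [(Ph3P)CuH]6 in excess, since the acidic OH consumes hydride. Copper hydride should attack the unhindered terminus C-6 from the lactone face and the extended enolate should protonate at C-7 to the cis ring fusion, which comes back to the route at 21.

Step 6 (photocycloaddition). The allene may add with the reversed orientation, placing the exocyclic methylene on C-7. Fallback, setting out from 7: the regioisomeric adduct F6 is ozonised (O3, then Me2S) to the cyclobutanone F7. Mannich-type α-methylenation at C-6 (paraformaldehyde, N-methylanilinium trifluoroacetate, THF, 65 °C) then comes back to the route at enone 11.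

Further compounds
F1 | step 12 | 1,2-dibromoheptan-3-one | BrCC(Br)C(=O)CCCC
F2 | step 12 | 2-bromohept-1-en-3-one | C=C(Br)C(=O)CCCC
F3 | step 12 | bromo ketone Diels–Alder adduct (Br and pentanoyl on C-3a, C-6=C-7) | CC(C)(C)OC(=O)C1C(Br)(C(=O)CCCC)CCC2=C1[C@@]1(C(O)OC3=O)CCC[C@H](O[Si](C)(C)C(C)(C)C)[C@@]213
F4 | step 12 | conjugated dienone (C-6=C-7 and C-3a=C-7a) | CC(C)(C)OC(=O)C1=C(C(=O)CCCC)CCC2=C1[C@@]1(C(O)OC3=O)CCC[C@H](O[Si](C)(C)C(C)(C)C)[C@@]213
F5 | step 13 | conjugated dienone (C-6=C-7 and C-3a=C-7a) | CC(C)(C)OC(=O)C1=C(C(=O)CCCC)CCC2=C1[C@@]1(C(O)OC3=O)CCC[C@H](O[Si](C)(C)C(C)(C)C)[C@@]213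
F6 | step 6 | regioisomeric photoadduct (=CH2 on C-7, CH2 at C-6) | C1C(=C)[C@@]2(COC3=O)CCC[C@H](O[Si](C)(C)C(C)(C)C)[C@@]123
F7 | step 6 | cyclobutanone (C-7 ketone, CH2 at C-6) | C1C(=O)[C@@]2(COC3=O)CCC[C@H](O[Si](C)(C)C(C)(C)C)[C@@]123
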